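**Strategy.** The dihydropyran ring (O1, C2, C3, C4, C4a, C8a) is cut across C3–C4 and O1–C2. In one operation an inverse-demand oxa-Diels–Alder reaction joins the ortho-quinone methide of ring A (O1=C8a–C4a=C4, C4 carrying the isobutyl group) to the (E)-styrene of ring B (C2=C3, C3 carrying the isopropyl group). The C3–C4 bond forms, the pyran ring closes and all three stereocentres are set under a chiral Brønsted acid. The precursors are two 3-methylbut-1-enyl arenes, a formylated phenol (ring A, the quinone methide tautomer) and a diformyl trimethoxybenzene (ring B), both made from aryl halides and one alkenylboronate; global O-demethylation ends the route.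

Key step: step 6

Remark: chroman numbering is used throughout (O1, C2 bearing ring B, C3 bearing isopropyl, C4 bearing isobutyl; ring A is the benzo ring), and the catalyst enantiomer in step 6 is chosen to deliver the (2R,3R,4S) series.

Step 1
Reactants: 1 3-methylbut-1-yne; 2 pinacolborane (4,4,5,5-tetramethyl-1,3,2-dioxaborolane)
Product: 3 (E)-4,4,5,5-tetramethyl-2-(3-methylbut-1-en-1-yl)-1,3,2-dioxaborolane
Conditions: Cp2Zr(H)Cl (5 mol%), Et3N (10 mol%), neat, 60 °C
Reagents that add atoms: none
Why: Zirconocene hydrochloride-catalysed hydroboration of a terminal alkyne runs by syn-hydrozirconation and Zr-to-B exchange and should give only the (E)-1-alkenylboronate.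

Step 2
Reactants: 4 4-hydroxy-2,6-dimethoxybenzaldehyde
Product: 5 4-hydroxy-3-iodo-2,6-dimethoxybenzaldehyde
Conditions: N-iodosuccinimide (1.0 equiv), CF3CO2H (cat.), MeCN, 0 °C to rt
Reagents that add atoms: N-iodosuccinimide, O=C1CCC(=O)N1I
Why: Electrophilic aromatic iodination ortho to the free phenol; the two ortho positions of 4 are equivalent, so only one regioisomer can form, and one equivalent of reagent limits di-iodination.

Step 3
Reactants: 5 4-hydroxy-3-iodo-2,6-dimethoxybenzaldehyde; 3 (E)-4,4,5,5-tetramethyl-2-(3-methylbut-1-en-1-yl)-1,3,2-dioxaborolane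
Product: 6 4-hydroxy-2,6-dimethoxy-3-[(E)-3-methylbut-1-en-1-yl]benzaldehyde
Conditions: Pd(OAc)2 (3 mol%), SPhos (6 mol%), K3PO4, 1,4-dioxane/H2O, 80 °C
Reagents that add atoms: none
Why: Suzuki–Miyaura coupling of an aryl iodide with an alkenylboronate retains the E geometry and tolerates the free phenol and the aldehyde under aqueous phosphate conditions.

Step 4
Reactants: 7 2-bromo-1,3,5-trimethoxybenzene
Product: 9 5-bromo-2,4,6-trimethoxybenzene-1,3-dicarbaldehyde, via 3-bromo-2,4,6-trimethoxybenzaldehyde 8 (not isolated)
Conditions: Cl2CHOMe (6 equiv), TiCl4 (6 equiv), CH2Cl2, 0 °C to rt; then 1 M HCl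
Reagents that add atoms: dichloromethyl methyl ether, COC(Cl)Cl; water, O
Why: Twofold Rieche formylation at the only two free ring positions, so no regiochemical question arises, and the three methoxy groups should keep the ring reactive enough for the second formylation under excess reagent.

Step 5
Reactants: 9 5-bromo-2,4,6-trimethoxybenzene-1,3-dicarbaldehyde; 3 (E)-4,4,5,5-tetramethyl-2-(3-methylbut-1-en-1-yl)-1,3,2-dioxaborolane
Product: 10 2,4,6-trimethoxy-5-[(E)-3-methylbut-1-en-1-yl]benzene-1,3-dicarbaldehyde
Conditions: Pd(OAc)2 (5 mol%), SPhos (10 mol%), K3PO4, toluene/H2O, 90 °C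
Reagents that add atoms: none
Why: Suzuki–Miyaura coupling of an electron-poor, di-ortho-substituted aryl bromide, a substrate class for which the bulky biaryl phosphine is suited; the E geometry of the boronate is retained.

Step 6
Reactants: 6 4-hydroxy-2,6-dimethoxy-3-[(E)-3-methylbut-1-en-1-yl]benzaldehyde; 10 2,4,6-trimethoxy-5-[(E)-3-methylbut-1-en-1-yl]benzene-1,3-dicarbaldehyde
Product: 12 (2R,3R,4S)-2-(3,5-diformyl-2,4,6-trimethoxyphenyl)-5,7-dimethoxy-4-(2-methylpropyl)-3-(propan-2-yl)-3,4-dihydro-2H-chromene-6-carbaldehyde, via ortho-quinone methide 11 (not isolated)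
Conditions: 3,3'-bis(2,4,6-triisopropylphenyl)-1,1'-binaphthalene-2,2'-diyl N-triflylphosphoramide (10 mol%, enantiomer giving (2R,3R,4S)-12), 10 (3 equiv), 6 added over 10 h, 5 Å MS, CH2Cl2, −20 °C to rt
Reagents that add atoms: none
Why: The phosphoramide protonates the electron-rich styrene of 6 at its β-carbon, which converts the 2-alkenylphenol into its tautomer, the ortho-quinone methide 11, held by hydrogen bonding through O1 to the chiral anion; this heterodiene (O1=C8a–C4a=C4) then adds to the (E)-alkene 10 in an inverse-electron-demand oxa-Diels–Alder reaction, with C4 bonding to the isopropyl-bearing carbon (C3) and O1 to the benzylic carbon (C2). The closest known reaction type is the chiral N-triflylphosphoramide- or phosphoric acid-catalysed (4+2) cycloaddition of ortho-quinone methides generated in situ with styrenes to give chromans. The dihydropyran ring is closed in an intermolecular, concerted but asynchronous (4+2) mode in which the C3–C4 bond forms in advance of O1–C2, and ring A regains aromaticity in the same event. C2 and C3 should be set trans by suprafacial addition to the (E)-alkene; C4 should be set cis to C3 because the methide is expected to react with the isobutyl chain syn to the carbonyl oxygen (allylic strain with the out-of-plane C5 methoxy group disfavours the other rotamer) while the isopropyl group on the bond-forming carbon takes the exo position, which places the C2 aryl endo; the absolute sense (2R,3R,4S) is to come from the chiral counter-anion shielding one face of C4. The step needs cross- over self-cycloaddition (6 is itself a dienophile for 11), which slow addition of 6 to an excess of 10 should secure, and a single direction of ring closure, which is secured because O1 is the only free oxygen of ring A.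

Step 7
Reactants: 12 (2R,3R,4S)-2-(3,5-diformyl-2,4,6-trimethoxyphenyl)-5,7-dimethoxy-4-(2-methylpropyl)-3-(propan-2-yl)-3,4-dihydro-2H-chromene-6-carbaldehyde
Product: 13 (2R,3R,4S)-2-(3,5-diformyl-2,4,6-trihydroxyphenyl)-5,7-dihydroxy-4-(2-methylpropyl)-3-(propan-2-yl)-3,4-dihydro-2H-chromene-6-carbaldehyde
Conditions: BBr3 (15 equiv), CH2Cl2, −78 °C to 0 °C; then H2O
Reagents that add atoms: none
Why: Lewis-acid cleavage of aryl methyl ethers, assisted here by chelation because each of the five methoxy groups is ortho to a formyl group; no stereocentre is a reacting centre.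

**Compound list**

1 | 3-methylbut-1-yne | CC(C)C#C | starting material
2 | pinacolborane (4,4,5,5-tetramethyl-1,3,2-dioxaborolane) | [H]B1OC(C)(C)C(C)(C)O1 | starting material
3 | (E)-4,4,5,5-tetramethyl-2-(3-methylbut-1-en-1-yl)-1,3,2-dioxaborolane | CC(C)/C=C/B1OC(C)(C)C(C)(C)O1 | intermediate
4 | 4-hydroxy-2,6-dimethoxybenzaldehyde | COc1cc(O)cc(OC)c1C=O | starting material
5 | 4-hydroxy-3-iodo-2,6-dimethoxybenzaldehyde | COc1cc(O)c(I)c(OC)c1C=O | intermediate
6 | 4-hydroxy-2,6-dimethoxy-3-[(E)-3-methylbut-1-en-1-yl]benzaldehyde | COc1cc(O)c(/C=C/C(C)C)c(OC)c1C=O | intermediate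
7 | 2-bromo-1,3,5-trimethoxybenzene | COc1cc(OC)c(Br)c(OC)c1 | starting material
8 | 3-bromo-2,4,6-trimethoxybenzaldehyde (not isolated) | COc1cc(OC)c(Br)c(OC)c1C=O | intermediate
9 | 5-bromo-2,4,6-trimethoxybenzene-1,3-dicarbaldehyde | COc1c(Br)c(OC)c(C=O)c(OC)c1C=O | intermediate
10 | 2,4,6-trimethoxy-5-[(E)-3-methylbut-1-en-1-yl]benzene-1,3-dicarbaldehyde | COc1c(/C=C/C(C)C)c(OC)c(C=O)c(OC)c1C=O | intermediate
11 | ortho-quinone methide, (3Z)-2,6-dimethoxy-3-(3-methylbutylidene)-4-oxocyclohexa-1,5-diene-1-carbaldehyde (not isolated) | CC(C)C/C=C1\C(=O)C=C(OC)C(C=O)=C1OC | intermediate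
12 | (2R,3R,4S)-2-(3,5-diformyl-2,4,6-trimethoxyphenyl)-5,7-dimethoxy-4-(2-methylpropyl)-3-(propan-2-yl)-3,4-dihydro-2H-chromene-6-carbaldehyde | CC(C)C[C@@H]1c2c(cc(OC)c(C=O)c2OC)O[C@@H](c2c(OC)c(C=O)c(OC)c(C=O)c2OC)[C@@H]1C(C)C | intermediate
13 | (2R,3R,4S)-2-(3,5-diformyl-2,4,6-trihydroxyphenyl)-5,7-dihydroxy-4-(2-methylpropyl)-3-(propan-2-yl)-3,4-dihydro-2H-chromene-6-carbaldehyde | CC(C)C[C@@H]1c2c(cc(O)c(C=O)c2O)O[C@@H](c2c(O)c(C=O)c(O)c(C=O)c2O)[C@@H]1C(C)C | target

**Step count.** Total: 7 steps. Longest linear sequence: 4 steps (steps 2, 3, 6, 7; the sequences 1, 3, 6, 7 and 4, 5, 6, 7 are equally long).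

**Steps most likely to fail**

Step 6 (key step). Three processes may defeat it: self-cycloaddition of 11 with its own precursor 6, approach of the dienophile in the exo-aryl or E-methide mode (which would give the C4 epimer), and insufficient facial discrimination by the catalyst. The fallback sets out from 6. Mukaiyama hydration (Co(acac)2, PhSiH3, O2, THF) should give the racemic benzylic alcohol 4-hydroxy-3-(1-hydroxy-3-methylbutyl)-2,6-dimethoxybenzaldehyde F1. Heated with an excess of 10 in toluene, F1 should lose water to 11 under acid-free conditions, where 6 cannot be re-ionised. The thermal cycloaddition should then give 12 together with its mirror image, the (2S,3S,4R)-cycloadduct F2. Chromatography on a chiral stationary phase separates the two, and the route is rejoined at 12.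

Step 7. The Lewis acid may ionise the benzylic C2–O1 bond (ring opening and loss of the C2 configuration), and the methoxy groups flanked on both sides may be cleaved incompletely. The fallback sets out from 12 and replaces Lewis-acid cleavage by nucleophilic demethylation: SN2 attack of a thiolate on the methyl groups (NaSEt, DMF, 100 °C, then acidic work-up), which does not activate the ring oxygen. It leads directly to 13 and makes no compound outside the list (F0).

Step 4. The reaction may stall after the first formylation, because 8 is deactivated by its TiCl4-complexed formyl group, and chelation may cause loss of a methyl ether. The fallback sets out from 7. Twofold bromomethylation (paraformaldehyde, HBr, AcOH) should give 2-bromo-4,6-bis(bromomethyl)-1,3,5-trimethoxybenzene F3. Kornblum oxidation (DMSO, NaHCO3, 100 °C) of both benzylic bromides then rejoins the route at 9.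

Further compounds
F1 | step 6 | 4-hydroxy-3-(1-hydroxy-3-methylbutyl)-2,6-dimethoxybenzaldehyde (racemic) | COc1cc(O)c(C(O)CC(C)C)c(OC)c1C=O
F2 | step 6 | (2S,3S,4R)-2-(3,5-diformyl-2,4,6-trimethoxyphenyl)-5,7-dimethoxy-4-(2-methylpropyl)-3-(propan-2-yl)-3,4-dihydro-2H-chromene-6-carbaldehyde | CC(C)C[C@H]1c2c(cc(OC)c(C=O)c2OC)O[C@H](c2c(OC)c(C=O)c(OC)c(C=O)c2OC)[C@H]1C(C)C
F0 | step 7 | none | none
F3 | step 4 | 2-bromo-4,6-bis(bromomethyl)-1,3,5-trimethoxybenzene | COc1c(Br)c(OC)c(CBr)c(OC)c1CBr
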